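1. At the reading of 0.250 h the red run, with first and second end groups charged equally, stood at 44.0% links. Read as a second-order approach, this gave me a link time of 0.318 h, the wait of a first end group at full [second end groups].

| flask | first end groups | second end groups | one-sided end groups | protic impurity | temperature | remark | time |
|---|---|---|---|---|---|---|---|
| teal | 0.33 M | 0.33 M | 6.6 mM | 0.165 M | 0 °C | run made earlier |  |
| red | 0.33 M | 0.33 M | 6.6 mM | 0.083 M | 0 °C | run made earlier |  |
| Friday's | 0.33 M | 0.330 M (fed, over 20 h) | 6.60 mM | 0.165 M | 0 °C | all else is in the flask from the start; the feed brings no volume worth counting | 30 h |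
| Sunday's | 0.33 M (in portions, 5, over 20 h) | 0.330 M | 6.60 mM | 0.165 M | 0 °C | first portion at the start, last at 20 h | 30 h |
| Thursday's | 0.33 M (fed, over 20 h) | 0.330 M | 6.60 mM | 0.165 M | 0 °C | all else is in the flask from the start; the feed brings no volume worth counting | 30 h |
| Wednesday's | 0.33 M | 0.330 M (fed, over 20 h) | 6.60 mM | 0.165 M |  | the addition at −20 °C, then warmed to 0 °C; the feed brings no volume worth counting | 30 h |
| Saturday's | 0.33 M | 0.330 M | 6.60 mM | 0.165 M |  | everything together at the start at −20 °C, warmed to 0 °C at 20 h | 30 h |

- teal (time / h: links / %): 1.50: 65.2; 5.00: 68.3; 8.00: 68.5; 12.0: 69.7; 20.0: 69.1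
- red (time / h: links / %): 0.250: 44.0; 0.833: 64.2; 1.33: 65.9; 2.00: 68.3; 3.00: 69.7

(scatter of a reading: 0.5 percentage points)

* the flask with the highest amount of links, in percent of the first end groups charged ("all alike" if they lie within 1.5 percentage points) (Friday's / Sunday's / Thursday's / Wednesday's / Saturday's / all alike)
* final links, as a percentage of the first end groups charged, in Friday's
* final links, as a percentage of the first end groups charged, in Sunday's
* final links, as a percentage of the first end groups charged, in Thursday's
* final links, as a percentage of the first end groups charged, in Wednesday's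
* final links, as a percentage of the first end groups charged, in Saturday's

- the earlier runs do not show what temperature does; that part of a forecast is a guess

2. Teal's last reading was 69.1% and red's 69.7%, although teal held twice the [protic impurity]. I bracketed Friday's, where first end groups wait through a feed of 20 h against a link time of 0.318 h.

3. Upper bound: if the plateau is an equilibrium, waiting costs nothing, and Friday's reaches teal's 69.1%.

4. Lower bound: I supposed that the missing 30.9% is irreversible loss of waiting first end groups, suffered within one link time. A first end group then survives each link time with a chance of 69.1%, which means a loss rate of 1.16 h⁻¹.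

5. The waiting number, loss rate times dosing time (a Damköhler number), is then 23.2.

6. Crudely, the feed finds partners for one loss lifetime, so the link share is one over the waiting number, 4.30%. Tightened, with the feed also consuming first end groups, the share is the natural logarithm of one plus the waiting number, divided by that number: 13.7%.

7. The forecast gave Friday's 69.5%, Sunday's 69.5%, Thursday's 69.5%, Wednesday's 69.3%, Saturday's 69.2%, and all alike, holding that "feed order and portions only change the route". Its Friday's value stands 0.4 percentage points above my upper bound, against a scatter of 0.5 points.

8. Friday's gave 32.0%, inside my bracket; Saturday's led at 72.1%, with Sunday's 68.6%, Thursday's 68.6% and Wednesday's 59.9%. At 30.0 h Friday's held 0.0787% first end groups but 60.4% of its second end groups. My waiting number of 23.2 had given 13.7%, which lies below Friday's by 18 points.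

    first end groups + second end groups → links (k = 0.00310 M⁻¹ s⁻¹, Ea = 45.0 kJ mol⁻¹)
    first end groups + one-sided end groups → capped ends (k = 0.0390 M⁻¹ s⁻¹, Ea = 51.0 kJ mol⁻¹)
    first end groups ⇌ dormant form (K = 12.0, k = 2.60 × 10⁻⁵ s⁻¹, Ea = 95.0 kJ mol⁻¹, ΔH = −46.0 kJ mol⁻¹)
    first end groups + protic impurity → quenched substrate (k = 3.10 × 10⁻⁴ M⁻¹ s⁻¹, Ea = 55.0 kJ mol⁻¹)
    links ⇌ isomer of the product (K = 0.240, k = 9.60 × 10⁻⁵ s⁻¹, Ea = 96.0 kJ mol⁻¹, ΔH = −21.0 kJ mol⁻¹)
    (constants at 0 °C)

9. With dosing over 6.00 h, Friday's scales to a waiting number of 6.97, which gives links of 29.8%. That run gave 46.8%.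

(The numbers in the tables were generated by integration for substances that don't exist, and the scatter is random.)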